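**Plan**

- Units are numbered 1 to 4 from the upper epigallocatechin to the terminal epicatechin.
- Retrosynthetic cuts: first the interflavan bond C4(unit 2)–C8(unit 3); then ring C of unit 2 at O1–C2 and C4a–C4; last C4(unit 1)–aryl, C4(unit 3)–C8(unit 4) and the gallate ester.
- Enabling feature: in unit 2, O1 and C4a are the hydroxyl oxygen and the ortho carbon of one phloroglucinol ring A (a 1,3-O,C-dinucleophile). C2–C3–C4 is a 1,3-dielectrophile at the oxidation level of a cis-α,β-epoxy aldehyde (C4 = CHO, C2 = benzylic epoxide carbon), and the C4–OH left behind is the leaving group for the next interflavan bond.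
- Forward order: units 1, 3 and 4 come from (−)-epigallocatechin and (−)-epicatechin. Unit 1 is ionised at C4 and capped with 3,5-bis(benzyloxy)phenol, ring C of unit 2 is annulated onto that phenol, the resulting flavan-3,4-diol is ionised and joined to C8 of the galloylated lower dimer, and hydrogenolysis ends the route.
- Stereochemistry: units 1, 3 and 4 from the chiral pool; C2 and C3 of unit 2 from one Jacobsen epoxidation (cis-epoxide, inversion at C2 on ring closure gives 2,3-cis); all three C4 centres by attack on a flavan-4-yl cation anti to the 3-oxygen (4β).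

Key step: step 8

Remark: the carbinol configuration at C4 of the flavan-3,4-diol made in the key step is left open, because that centre is ionised in the following coupling and both epimers serve.

**Step 1**
Reactants: 1 (−)-epigallocatechin
Product: 3 5,7,3′,4′,5′-penta-O-benzyl-(−)-epigallocatechin
Conditions: BnBr (5.2 equiv), K2CO3, DMF, 0 °C → rt
Reagents that add atoms: benzyl bromide (2), BrCc1ccccc1
Why: Williamson etherification of the five phenols should leave the much less acidic secondary 3-OH free and touches no stereocentre.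

**Step 2**
Reactants: 3 5,7,3′,4′,5′-penta-O-benzyl-(−)-epigallocatechin
Product: 5 4β-(2-ethoxyethoxy)-5,7,3′,4′,5′-penta-O-benzyl-epigallocatechin
Conditions: DDQ (2 equiv), 2-ethoxyethanol (5 equiv), CH2Cl2, rt
Reagents that add atoms: 2-ethoxyethanol (4), CCOCCO
Why: DDQ benzylic oxidation (hydride abstraction at C4, cation stabilised by ring A) followed by capture by the alcohol anti to the axial 3-OH should give the 4β-ether, as is general for benzylated 2,3-cis-flavan-3-ols.

**Step 3**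
Reactants: 5 4β-(2-ethoxyethoxy)-5,7,3′,4′,5′-penta-O-benzyl-epigallocatechin
Product: 7 8-bromo-4β-(2-ethoxyethoxy)-5,7,3′,4′,5′-penta-O-benzyl-epigallocatechin
Conditions: NBS (1.05 equiv), CH2Cl2, −40 → 0 °C
Reagents that add atoms: N-bromosuccinimide (6), O=C1CCC(=O)N1Br
Why: Electrophilic aromatic bromination should take place at C8, the most nucleophilic carbon of a 5,7-di-O-benzylflavan, which blocks unit 1 as a nucleophile in all later cationic couplings.

**Step 4**
Reactants: 7 8-bromo-4β-(2-ethoxyethoxy)-5,7,3′,4′,5′-penta-O-benzyl-epigallocatechin; 8 3,5-bis(benzyloxy)phenol (3 equiv)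
Product: 9 2-(8-bromo-5,7,3′,4′,5′-penta-O-benzyl-epigallocatechin-4β-yl)-3,5-bis(benzyloxy)phenol
Conditions: TMSOTf (0.2 equiv), CH2Cl2, −78 → −40 °C
Reagents that add atoms: none
Why: Friedel–Crafts arylation of the flavan-4-yl cation released from the 4-alkoxy group should occur anti to the 3-OH (4β) and at the carbon ortho to the free hydroxyl of 8, which is less hindered than the carbon between the two benzyloxy groups and is also the site reached by O→C return of any O-alkylated ion pair.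

**Step 5**
Reactants: 10 3,4,5-tris(benzyloxy)benzaldehyde; 11 methyl 2-[bis(2,2,2-trifluoroethoxy)phosphoryl]acetate
Product: 12 methyl (Z)-3-[3,4,5-tris(benzyloxy)phenyl]prop-2-enoate
Conditions: KN(SiMe3)2, 18-crown-6, THF, −78 °C
Reagents that add atoms: none
Why: Still–Gennari olefination should give the Z-enoate because the electron-poor phosphonate eliminates fast and irreversibly from the kinetically formed adduct.

**Step 6**
Reactants: 12 methyl (Z)-3-[3,4,5-tris(benzyloxy)phenyl]prop-2-enoate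
Product: 14 methyl (2S,3S)-3-[3,4,5-tris(benzyloxy)phenyl]oxirane-2-carboxylate (cis)
Conditions: (S,S)-N,N′-bis(3,5-di-tert-butylsalicylidene)-1,2-cyclohexanediaminomanganese chloride (6 mol %), NaOCl (aq, pH 11.3), 4-phenylpyridine N-oxide, CH2Cl2, 0 °C
Reagents that add atoms: sodium hypochlorite (13), [Na+].[O-]Cl
Why: Jacobsen–Katsuki epoxidation of a cis-cinnamate should transfer oxygen to one enantioface of the Z-alkene, and the (S,S)-ligand is expected to give the (2S,3S)-cis-glycidate by analogy with the (R,R)-catalyst/(2R,3R)-epoxide pairing of the parent cis-cinnamate ester, so this step sets both C2 and C3 of unit 2 (any trans-epoxide from stepwise collapse is removed by chromatography).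

**Step 7**
Reactants: 14 methyl (2S,3S)-3-[3,4,5-tris(benzyloxy)phenyl]oxirane-2-carboxylate (cis)
Product: 15 (2S,3S)-3-[3,4,5-tris(benzyloxy)phenyl]oxirane-2-carbaldehyde (cis)
Conditions: iBu2AlH (1.1 equiv), toluene/CH2Cl2, −78 °C; aq Rochelle salt
Reagents that add atoms: none
Why: Partial ester reduction with DIBAL-H should stop at the aluminium hemiacetal at −78 °C and release the aldehyde on work-up, and the epoxide carbons are not enolisable so both stereocentres are kept.

**Step 8**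
Reactants: 9 2-(8-bromo-5,7,3′,4′,5′-penta-O-benzyl-epigallocatechin-4β-yl)-3,5-bis(benzyloxy)phenol; 15 (2S,3S)-3-[3,4,5-tris(benzyloxy)phenyl]oxirane-2-carbaldehyde (cis, 1.3 equiv)
Product: 17 8-bromo-penta-O-benzyl-epigallocatechin-(4β→8)-(penta-O-benzyl-4-hydroxy-epigallocatechin) as its C4 epimers, via epoxy carbinol adduct 16 (not isolated)
Conditions: Ti(OiPr)4 (2.2 equiv), toluene, rt, iPrOH removed in vacuo; then 15, toluene, 0 °C → rt; then 45 °C; aq Rochelle salt
Reagents that add atoms: none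
Why: Proposed new method: the titanium aryloxide of 9 binds the aldehyde of 15 and delivers its only free ortho carbon (the later C4a) to the carbonyl carbon through a six-membered cyclic transition state, which forms C4a–C4 and gives the titanium-bound epoxy carbinol 16; on warming, titanium activates the epoxide and the phenol oxygen opens it at the benzylic carbon with inversion, which forms O1–C2. The closest known reactions are the ortho-specific hydroxyalkylation of titanium and magnesium phenoxides with α-oxygenated aldehydes, the Ti(OiPr)4-mediated opening of 2,3-epoxy alcohols at the carbon remote from the carbinol, and the acid-mediated cyclisation of ortho-(3-aryloxiranylmethyl)phenols to flavan-3-ols, but their union in one flask as a (3+3) annulation of a phenol with a cis-epoxy aldehyde to a flavan-3,4-diol has not been shown. Ring C of unit 2 closes by 6-endo-tet anti opening of the epoxide, and the competing 5-exo attack at C3 is disfavoured by the benzylic, cation-stabilising character of C2 and by the titanium preference for the remote carbon. C3 keeps the epoxide configuration set in step 6, C2 arises by stereospecific inversion so that the cis-epoxide gives the 2,3-cis (2R,3R) ring, and the C4 carbinol needs no control because it is ionised in step 12. The step needs ortho-C attack instead of para-C or O attack on the aldehyde (secured by the metal template and the single free ortho CH) and the 4→8 instead of the 4→6 ring (secured because the only free hydroxyl of 9 is the one next to the carbon that bears unit 1, the other ring A oxygens being benzylated), while unit 1 stays inert because its C8 is brominated.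

**Step 9**
Reactants: 5 4β-(2-ethoxyethoxy)-5,7,3′,4′,5′-penta-O-benzyl-epigallocatechin; 18 3,4,5-tris(benzyloxy)benzoic acid
Product: 19 4β-(2-ethoxyethoxy)-5,7,3′,4′,5′-penta-O-benzyl-epigallocatechin 3-O-[3,4,5-tris(benzyloxy)benzoate]
Conditions: DCC, DMAP, CH2Cl2, 0 °C → rt
Reagents that add atoms: none
Why: Steglich esterification should acylate the only free hydroxyl (the axial 3-OH) without touching the acid-labile 4-alkoxy group or any stereocentre.

**Step 10**
Reactants: 20 (−)-epicatechin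
Product: 21 5,7,3′,4′-tetra-O-benzyl-(−)-epicatechin
Conditions: BnBr (4.2 equiv), K2CO3, DMF, 0 °C → rt
Reagents that add atoms: benzyl bromide (2), BrCc1ccccc1
Why: Williamson etherification of the four phenols should leave the secondary 3-OH free and touches no stereocentre.

**Step 11**
Reactants: 19 4β-(2-ethoxyethoxy)-5,7,3′,4′,5′-penta-O-benzyl-epigallocatechin 3-O-[3,4,5-tris(benzyloxy)benzoate]; 21 5,7,3′,4′-tetra-O-benzyl-(−)-epicatechin (4 equiv)
Product: 22 [5,7,3′,4′,5′-penta-O-benzyl-3-O-(tri-O-benzylgalloyl)-epigallocatechin]-(4β→8)-[5,7,3′,4′-tetra-O-benzyl-epicatechin]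
Conditions: TMSOTf (0.1 equiv), CH2Cl2, −78 °C
Reagents that add atoms: none
Why: Lewis-acid-mediated flavan-4-yl cation/arene coupling (Friedel–Crafts type) should join C8 of 21, its most nucleophilic carbon, to C4 of 19 anti to the 3-acyloxy group, which also shields the α face, giving the 4β→8 bond, while the excess of 21 suppresses self-condensation of 19.

**Step 12**
Reactants: 17 8-bromo-penta-O-benzyl-epigallocatechin-(4β→8)-(penta-O-benzyl-4-hydroxy-epigallocatechin); 22 lower dimer (1.5 equiv)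
Product: 23 fully protected tetramer (22 benzyl ethers, bromine at C8 of unit 1)
Conditions: TMSOTf (0.5 equiv), 4 Å MS, CH2Cl2, −78 → −30 °C
Reagents that add atoms: none
Why: Ionisation of the benzylic C4–OH of the flavan-3,4-diol (either epimer) to the flavan-4-yl cation and Friedel–Crafts attack by C8 of unit 3, the only free C8 in 22, anti to the axial 3-OH of unit 2 should set the last stereocentre as 4β, and the bromine at C8 of unit 1 keeps 17 from condensing with itself.

**Step 13**
Reactants: 23 fully protected tetramer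
Product: 24 target
Conditions: H2 (1 atm), Pd(OH)2/C, NaOAc (1.5 equiv), THF/MeOH/H2O, rt
Reagents that add atoms: none
Why: Catalytic hydrogenolysis should cleave the 22 benzyl ethers and the aryl C–Br bond in one operation while the gallate ester, the interflavan bonds and all stereocentres stay untouched, with sodium acetate buffering the HBr.

**Compound list**

1 | (−)-epigallocatechin, (2R,3R) | O[C@@H]1Cc2c(O)cc(O)cc2O[C@@H]1c1cc(O)c(O)c(O)c1 | starting material
2 | benzyl bromide | BrCc1ccccc1 | starting material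
3 | 5,7,3′,4′,5′-penta-O-benzyl-(−)-epigallocatechin (3-OH free) | O[C@@H]1Cc2c(OCc3ccccc3)cc(OCc3ccccc3)cc2O[C@@H]1c1cc(OCc2ccccc2)c(OCc2ccccc2)c(OCc2ccccc2)c1 | intermediate
4 | 2-ethoxyethanol | CCOCCO | starting material
5 | 4β-(2-ethoxyethoxy)-5,7,3′,4′,5′-penta-O-benzyl-epigallocatechin (2α-aryl, 3α-OH, 4β-OR) | CCOCCO[C@H]1c2c(OCc3ccccc3)cc(OCc3ccccc3)cc2O[C@H](c2cc(OCc3ccccc3)c(OCc3ccccc3)c(OCc3ccccc3)c2)[C@@H]1O | intermediate
6 | N-bromosuccinimide | O=C1CCC(=O)N1Br | starting material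
7 | 8-bromo-4β-(2-ethoxyethoxy)-5,7,3′,4′,5′-penta-O-benzyl-epigallocatechin | CCOCCO[C@H]1c2c(OCc3ccccc3)cc(OCc3ccccc3)c(Br)c2O[C@H](c2cc(OCc3ccccc3)c(OCc3ccccc3)c(OCc3ccccc3)c2)[C@@H]1O | intermediate
8 | 3,5-bis(benzyloxy)phenol | Oc1cc(OCc2ccccc2)cc(OCc2ccccc2)c1 | starting material
9 | 2-(8-bromo-5,7,3′,4′,5′-penta-O-benzyl-epigallocatechin-4β-yl)-3,5-bis(benzyloxy)phenol | Oc1cc(OCc2ccccc2)cc(OCc2ccccc2)c1[C@H]1c2c(OCc3ccccc3)cc(OCc3ccccc3)c(Br)c2O[C@H](c2cc(OCc3ccccc3)c(OCc3ccccc3)c(OCc3ccccc3)c2)[C@@H]1O | intermediate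
10 | 3,4,5-tris(benzyloxy)benzaldehyde | O=Cc1cc(OCc2ccccc2)c(OCc2ccccc2)c(OCc2ccccc2)c1 | starting material
11 | methyl 2-[bis(2,2,2-trifluoroethoxy)phosphoryl]acetate | COC(=O)CP(=O)(OCC(F)(F)F)OCC(F)(F)F | starting material
12 | methyl (Z)-3-[3,4,5-tris(benzyloxy)phenyl]prop-2-enoate | COC(=O)/C=C\c1cc(OCc2ccccc2)c(OCc2ccccc2)c(OCc2ccccc2)c1 | intermediate
13 | sodium hypochlorite | [Na+].[O-]Cl | starting material
14 | methyl (2S,3S)-3-[3,4,5-tris(benzyloxy)phenyl]oxirane-2-carboxylate (cis-epoxide) | COC(=O)[C@H]1O[C@H]1c1cc(OCc2ccccc2)c(OCc2ccccc2)c(OCc2ccccc2)c1 | intermediate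
15 | (2S,3S)-3-[3,4,5-tris(benzyloxy)phenyl]oxirane-2-carbaldehyde (cis-epoxide) | O=C[C@H]1O[C@H]1c1cc(OCc2ccccc2)c(OCc2ccccc2)c(OCc2ccccc2)c1 | intermediate
16 | epoxy carbinol adduct: phenol 9 carrying at its free ortho carbon a CH(OH) group bonded to the cis-epoxide of 15 (carbinol epimers; titanium-bound in the flask) | Oc1c(C(O)[C@H]2O[C@H]2c2cc(OCc3ccccc3)c(OCc3ccccc3)c(OCc3ccccc3)c2)c(OCc2ccccc2)cc(OCc2ccccc2)c1[C@H]1c2c(OCc3ccccc3)cc(OCc3ccccc3)c(Br)c2O[C@H](c2cc(OCc3ccccc3)c(OCc3ccccc3)c(OCc3ccccc3)c2)[C@@H]1O | intermediate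
17 | 8-bromo-5,7,3′,4′,5′-penta-O-benzyl-epigallocatechin-(4β→8)-[5,7,3′,4′,5′-penta-O-benzyl-4-hydroxy-epigallocatechin] (unit 2 is a (2R,3R)-flavan-3,4-diol, 2α-aryl, 3α-OH; C4 epimers) | OC1c2c(OCc3ccccc3)cc(OCc3ccccc3)c([C@H]3c4c(OCc5ccccc5)cc(OCc5ccccc5)c(Br)c4O[C@H](c4cc(OCc5ccccc5)c(OCc5ccccc5)c(OCc5ccccc5)c4)[C@@H]3O)c2O[C@H](c2cc(OCc3ccccc3)c(OCc3ccccc3)c(OCc3ccccc3)c2)[C@@H]1O | intermediate
18 | 3,4,5-tris(benzyloxy)benzoic acid | OC(=O)c1cc(OCc2ccccc2)c(OCc2ccccc2)c(OCc2ccccc2)c1 | starting material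
19 | 4β-(2-ethoxyethoxy)-5,7,3′,4′,5′-penta-O-benzyl-epigallocatechin 3-O-[3,4,5-tris(benzyloxy)benzoate] | CCOCCO[C@H]1c2c(OCc3ccccc3)cc(OCc3ccccc3)cc2O[C@H](c2cc(OCc3ccccc3)c(OCc3ccccc3)c(OCc3ccccc3)c2)[C@@H]1OC(=O)c1cc(OCc2ccccc2)c(OCc2ccccc2)c(OCc2ccccc2)c1 | intermediate
20 | (−)-epicatechin, (2R,3R) | O[C@@H]1Cc2c(O)cc(O)cc2O[C@@H]1c1ccc(O)c(O)c1 | starting material
21 | 5,7,3′,4′-tetra-O-benzyl-(−)-epicatechin (3-OH free) | O[C@@H]1Cc2c(OCc3ccccc3)cc(OCc3ccccc3)cc2O[C@@H]1c1ccc(OCc2ccccc2)c(OCc2ccccc2)c1 | intermediate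
22 | [5,7,3′,4′,5′-penta-O-benzyl-3-O-(tri-O-benzylgalloyl)-epigallocatechin]-(4β→8)-[5,7,3′,4′-tetra-O-benzyl-epicatechin] | O=C(O[C@@H]1[C@@H](c2c(OCc3ccccc3)cc(OCc3ccccc3)c3c2O[C@H](c2ccc(OCc4ccccc4)c(OCc4ccccc4)c2)[C@H](O)C3)c2c(OCc3ccccc3)cc(OCc3ccccc3)cc2O[C@@H]1c1cc(OCc2ccccc2)c(OCc2ccccc2)c(OCc2ccccc2)c1)c1cc(OCc2ccccc2)c(OCc2ccccc2)c(OCc2ccccc2)c1 | intermediate
23 | protected tetramer (22 benzyl ethers, bromine at C8 of unit 1) | O=C(O[C@@H]1[C@@H](c2c(OCc3ccccc3)cc(OCc3ccccc3)c3c2O[C@H](c2ccc(OCc4ccccc4)c(OCc4ccccc4)c2)[C@H](O)C3)c2c(OCc3ccccc3)cc(OCc3ccccc3)c([C@H]3c4c(OCc5ccccc5)cc(OCc5ccccc5)c([C@H]5c6c(OCc7ccccc7)cc(OCc7ccccc7)c(Br)c6O[C@H](c6cc(OCc7ccccc7)c(OCc7ccccc7)c(OCc7ccccc7)c6)[C@@H]5O)c4O[C@H](c4cc(OCc5ccccc5)c(OCc5ccccc5)c(OCc5ccccc5)c4)[C@@H]3O)c2O[C@@H]1c1cc(OCc2ccccc2)c(OCc2ccccc2)c(OCc2ccccc2)c1)c1cc(OCc2ccccc2)c(OCc2ccccc2)c(OCc2ccccc2)c1 | intermediate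
24 | target (all units 2R,3R; extension units 2,3-cis-3,4-trans) | O=C(O[C@@H]1[C@@H](c2c(O)cc(O)c3c2O[C@H](c2ccc(O)c(O)c2)[C@H](O)C3)c2c(O)cc(O)c([C@H]3c4c(O)cc(O)c([C@H]5c6c(O)cc(O)cc6O[C@H](c6cc(O)c(O)c(O)c6)[C@@H]5O)c4O[C@H](c4cc(O)c(O)c(O)c4)[C@@H]3O)c2O[C@@H]1c1cc(O)c(O)c(O)c1)c1cc(O)c(O)c(O)c1 | target

**Step count and risks**

Total steps: 13. Longest linear sequence: 7 steps (steps 1, 2, 3, 4, 8, 12, 13).

Step 8 (proposed new method) is the step most likely to fail. The aldehyde may be consumed by hydride transfer from an isopropoxide ligand before the hindered aryloxide adds. The epoxide may open in the 5-exo mode or through an SN1 path that scrambles C2. The new, very electron-rich carbinol may ionise and oligomerise. The fallback uses known chemistry, sets out from 5 and 7 and comes back at 23; unit 2 is then taken from the pool instead of being built. Compound 5 is treated with 2,6-dimethylbenzenethiol and BF3·OEt2 (CH2Cl2, −78 → 0 °C) to give the 4β-(2,6-dimethylphenylthio) ether of penta-O-benzyl-epigallocatechin F1, whose C4–S bond is inert to hard Lewis acids. Compound 7 is ionised with BF3·OEt2 at −78 °C in the presence of F1, whose free C8 attacks to give the 8-bromo-epigallocatechin-(4β→8)-epigallocatechin 4β-thioether F2. F2 is then activated with I2 and Ag2O (CH2Cl2, −78 → 0 °C) in the presence of 22 to give 23. This path replaces steps 4 to 8 and step 12.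

Step 12 is the second risk. The hindered dimer 22 may react slowly or at C6 positions, the product may be alkylated again, and the Lewis acid may cleave interflavan bonds if the temperature has to be raised. The fallback sets out from 17 and 19 and comes back at 23; it changes the order to a linear one with orthogonal leaving groups. Compound 19 is converted with 2,6-dimethylbenzenethiol and BF3·OEt2 into the 4β-(2,6-dimethylphenylthio) ether of the benzylated epigallocatechin gallate F3. Diol 17 is ionised (TMSOTf, −78 °C) in the presence of this small monomer to give the trimer thioether F4. F4 is activated with I2 and Ag2O in the presence of a large excess of the cheap monomer 21 to give 23.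

Step 4 is the third risk. The cation may be captured at the carbon para to the hydroxyl of 8, at oxygen, or twice, so that the ortho-linked phenol needed for the 4→8 ring is the minor product. The fallback sets out from 7 and comes back at 9; it uses a symmetric nucleophile for which only one C-adduct exists. Compound 7 and phloroglucinol (5 equiv, BF3·OEt2, 1,4-dioxane/CH2Cl2) give the 4β-(2,4,6-trihydroxyphenyl) adduct of 8-bromo-penta-O-benzyl-epigallocatechin F5. Controlled benzylation (BnBr 2.0 equiv, K2CO3, acetone) of the unhindered para hydroxyl and of one of the two equivalent, hindered ortho hydroxyls should then return 9.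

**Further compounds**

F1 | step 8 | 4β-(2,6-dimethylphenylthio)-5,7,3′,4′,5′-penta-O-benzyl-epigallocatechin | Cc1cccc(C)c1S[C@H]1c2c(OCc3ccccc3)cc(OCc3ccccc3)cc2O[C@H](c2cc(OCc3ccccc3)c(OCc3ccccc3)c(OCc3ccccc3)c2)[C@@H]1O
F2 | step 8 | (8-bromo-penta-O-benzyl-epigallocatechin)-(4β→8)-[4β-(2,6-dimethylphenylthio)-penta-O-benzyl-epigallocatechin] | Cc1cccc(C)c1S[C@H]1c2c(OCc3ccccc3)cc(OCc3ccccc3)c([C@H]3c4c(OCc5ccccc5)cc(OCc5ccccc5)c(Br)c4O[C@H](c4cc(OCc5ccccc5)c(OCc5ccccc5)c(OCc5ccccc5)c4)[C@@H]3O)c2O[C@H](c2cc(OCc3ccccc3)c(OCc3ccccc3)c(OCc3ccccc3)c2)[C@@H]1O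
F3 | step 12 | 4β-(2,6-dimethylphenylthio)-5,7,3′,4′,5′-penta-O-benzyl-epigallocatechin 3-O-[3,4,5-tris(benzyloxy)benzoate] | Cc1cccc(C)c1S[C@H]1c2c(OCc3ccccc3)cc(OCc3ccccc3)cc2O[C@H](c2cc(OCc3ccccc3)c(OCc3ccccc3)c(OCc3ccccc3)c2)[C@@H]1OC(=O)c1cc(OCc2ccccc2)c(OCc2ccccc2)c(OCc2ccccc2)c1
F4 | step 12 | (8-bromo-penta-O-benzyl-epigallocatechin)-(4β→8)-(penta-O-benzyl-epigallocatechin)-(4β→8)-[4β-(2,6-dimethylphenylthio)-penta-O-benzyl-3-O-(tri-O-benzylgalloyl)-epigallocatechin] | Cc1cccc(C)c1S[C@H]1c2c(OCc3ccccc3)cc(OCc3ccccc3)c([C@H]3c4c(OCc5ccccc5)cc(OCc5ccccc5)c([C@H]5c6c(OCc7ccccc7)cc(OCc7ccccc7)c(Br)c6O[C@H](c6cc(OCc7ccccc7)c(OCc7ccccc7)c(OCc7ccccc7)c6)[C@@H]5O)c4O[C@H](c4cc(OCc5ccccc5)c(OCc5ccccc5)c(OCc5ccccc5)c4)[C@@H]3O)c2O[C@H](c2cc(OCc3ccccc3)c(OCc3ccccc3)c(OCc3ccccc3)c2)[C@@H]1OC(=O)c1cc(OCc2ccccc2)c(OCc2ccccc2)c(OCc2ccccc2)c1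
F5 | step 4 | 2-(8-bromo-5,7,3′,4′,5′-penta-O-benzyl-epigallocatechin-4β-yl)benzene-1,3,5-triol | Oc1cc(O)cc(O)c1[C@H]1c2c(OCc3ccccc3)cc(OCc3ccccc3)c(Br)c2O[C@H](c2cc(OCc3ccccc3)c(OCc3ccccc3)c(OCc3ccccc3)c2)[C@@H]1O
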